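**Assumption:** (−)-sclareol, (13R)-labd-14-ene-8α,13-diol, is taken as a commercially available bulk terpenoid; labdane numbering is used throughout.

## Retrosynthetic overview

1. 4 ⇒ 3: the acetate is the last bond made, by selective acylation of the primary C15–OH of the tetraol.
2. 3 ⇒ 2 ⇒ 1: C14–O and C15–O are made together by a [3+2] cycloaddition of OsO4 (as its TMEDA complex) across the vinyl group of sclareol; the osmate chelate 2 is isolated, then hydrolysed.
3. Ring order: rings A and B (C5, C8, C9, C10) and the C13 carbinol are bought intact in 1. The only ring the route forms is the five-membered osmate ring (O–C15–C14–O–Os), which is opened again in step 2.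
4. Stereochemistry: five stereocentres are purchased; C14 is set in the cycloaddition by hydrogen-bond delivery from the C13 hydroxyl. This induction is modest, so the 14S epimer is removed at the chelate stage.

## Route

**Step 1**
Reactants: 1 (−)-sclareol
Product: 2 OsO2(TMEDA) 14,15-glycolate of (13R,14R)-labdane-8α,13,14,15-tetraol (cyclic osmate ester chelate, hexavalent osmium)
Conditions: OsO4 (1.05 equiv), TMEDA (1.1 equiv), CH2Cl2, −78 °C, 1 h; flash chromatography on SiO2 to remove the 14S chelate
Reagents that add atoms: osmium tetroxide, O=[Os](=O)(=O)=O; N,N,N′,N′-tetramethylethylenediamine (TMEDA), CN(C)CCN(C)C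
Why: Suprafacial [3+2] cycloaddition of the OsO4–TMEDA complex to the vinyl group (hydrogen-bond-directed osmylation, Donohoe conditions) closes the osmate ring and makes both C–O bonds at once; the C13 hydroxyl binds the reagent and delivers it syn to itself with the C13 methyl in the alkene plane and the C12 chain anti, which gives 14R, but because a methyl/methylene-substituted carbinol discriminates only modestly (roughly 2:1 expected) the 14S chelate is separated here.

**Step 2**
Reactants: 2 OsO2(TMEDA) 14,15-glycolate
Product: 3 (13R,14R)-labdane-8α,13,14,15-tetraol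
Conditions: Na2SO3 (sat. aq.), THF, reflux, 3 h
Reagents that add atoms: none
Why: Reductive hydrolysis of the osmate ester, in which sulfite reduces hexavalent osmium and water cleaves only Os–O bonds, so C14 and C15 keep their configuration and the tertiary alcohols are untouched.

**Step 3**
Reactants: 3 (13R,14R)-labdane-8α,13,14,15-tetraol
Product: 4 (13R,14R)-8α,13,14-trihydroxylabdan-15-yl acetate (CNP0523287.1)
Conditions: AcCl (1.05 equiv), 2,4,6-collidine (2 equiv), CH2Cl2, −78 °C
Reagents that add atoms: acetyl chloride, CC(Cl)=O
Why: Kinetically selective O-acylation (acetyl chloride/collidine protocol for primary alcohols): at −78 °C the unhindered primary C15–OH reacts far faster than the C14–OH next to a quaternary carbon or the two tertiary alcohols, the weak base suppresses 15→14 acyl migration, and no stereocentre is touched.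

## Compound list

1 | (−)-sclareol, (13R)-labd-14-ene-8α,13-diol | C=C[C@](C)(O)CC[C@@H]1[C@@]2(C)CCCC(C)(C)[C@@H]2CC[C@@]1(C)O | starting material
2 | OsO2(TMEDA) 14,15-glycolate of (13R,14R)-labdane-8α,13,14,15-tetraol | O=[Os-2]12(=O)(OC[C@@H](O1)[C@](C)(O)CC[C@@H]3[C@@]4(C)CCCC(C)(C)[C@@H]4CC[C@@]3(C)O)[N+](C)(C)CC[N+]2(C)C | intermediate
3 | (13R,14R)-labdane-8α,13,14,15-tetraol | OC[C@@H](O)[C@](C)(O)CC[C@@H]1[C@@]2(C)CCCC(C)(C)[C@@H]2CC[C@@]1(C)O | intermediate
4 | (13R,14R)-8α,13,14-trihydroxylabdan-15-yl acetate | CC(=O)OC[C@@H](O)[C@](C)(O)CC[C@@H]1[C@@]2(C)CCCC(C)(C)[C@@H]2CC[C@@]1(C)O | target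

## Totals and risks

Total step count: 3. Longest linear sequence: 3.

**Most likely to fail, first: step 1 (facial selectivity at C14).** The C13 carbinol carries methyl and a CH2 chain, so 1,2-induction is weak. The sense is predicted by the directed model, but the ratio is uncertain, and aqueous undirected osmylation would be expected to favour 14S. The fallback gives up on higher induction and recycles the wrong epimer. It sets out from 1, which step 1 also converts into the (14S) chelate F1. F1 is hydrolysed with aqueous Na2SO3 to the (13R,14S)-tetraol F2. F2 is closed with 1,1′-thiocarbonyldiimidazole (THF, reflux) to the 14,15-cyclic thionocarbonate F3. F3 is heated with P(OMe)3 (Corey–Winter olefination, a stereospecific cycloreversion that does not touch C13) to regenerate sclareol. The fallback comes back to the route at 1, so all material can be funnelled through 2 over repeated cycles.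

**Second: step 3 (mono-acetylation).** The risks are over-acylation at C14 and 15→14 acyl migration on work-up. The fallback replaces rate-based selection by covalent activation of the diol. It sets out from 3, which is heated with Bu2SnO in MeOH and evaporated to give the 14,15-O-dibutylstannylene acetal F4. F4 reacts with AcCl (1.0 equiv, CH2Cl2, 0 °C) at the primary oxygen only. Aqueous work-up releases the C14–OH, and the fallback comes back to the route at 4.

**Third: step 2 (release of the tetraol).** TMEDA osmate chelates are robust, and the very polar tetraol can be lost to the aqueous sulfite phase. The fallback avoids an isolated chelate altogether. It sets out from 1 and runs the cycloaddition with catalytic OsO4 (5 mol %) and Me3NO·2H2O in CH2Cl2 at room temperature, so the glycol is freed by oxidative turnover of the osmate ester in the flask. It comes back to the route at 3, obtained as a C14-epimer mixture that is then separated after step 3 as the less polar monoacetates. No compound outside the list is made (F0).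

## Further compounds

F1 | step 1 | OsO2(TMEDA) 14,15-glycolate of (13R,14S)-labdane-8α,13,14,15-tetraol | O=[Os-2]12(=O)(OC[C@H](O1)[C@](C)(O)CC[C@@H]3[C@@]4(C)CCCC(C)(C)[C@@H]4CC[C@@]3(C)O)[N+](C)(C)CC[N+]2(C)C
F2 | step 1 | (13R,14S)-labdane-8α,13,14,15-tetraol | OC[C@H](O)[C@](C)(O)CC[C@@H]1[C@@]2(C)CCCC(C)(C)[C@@H]2CC[C@@]1(C)O
F3 | step 1 | 14,15-cyclic thionocarbonate of (13R,14S)-labdane-8α,13,14,15-tetraol | S=C1OC[C@H](O1)[C@](C)(O)CC[C@@H]2[C@@]3(C)CCCC(C)(C)[C@@H]3CC[C@@]2(C)O
F0 | step 2 | none | none
F4 | step 3 | 14,15-O-dibutylstannylene acetal of (13R,14R)-labdane-8α,13,14,15-tetraol | CCCC[Sn]1(CCCC)OC[C@@H](O1)[C@](C)(O)CC[C@@H]2[C@@]3(C)CCCC(C)(C)[C@@H]3CC[C@@]2(C)O
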